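**Retrosynthetic overview**
1. Feature: in ring A (C1–C9a–C9–C10–C11–C12) the quaternary C1 bears an oxygen and the C2 arm and lies between C9a and C12. It is therefore the para carbon of a p-quinol, and ring B (C1–O–C14–C13–C12) is the acrylate of that quinol folded back from C13 onto C12.
2. Endgame cuts: N–C3 (ring D, SN2 on a C3 chloride) and N=C9a (ring C, aza-Wittig of a C5 azide). These lead to a C9a ketone carrying the C5–C8 chain on C9, ethyl on C10, protected OH on C11 and ring E.
3. Ring E is cut at C18–C19 (2-carboxyallyl addition to a C3-chlorinated C18 aldehyde). Ethyl (cuprate at C10) and the chain (Negishi at C9) are cut from a C9a enone, which a Wharton transposition and a C11 oxygenation connect to the C10 enone.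
4. That enone arises by C12–C13 bond formation in a catalytic enantioselective Rauhut–Currier desymmetrisation of an achiral quinol acrylate, three steps from 3-(4-hydroxyphenyl)propan-1-ol. The arm is carried as the C2–C3–C18 silyl ether, because a carbonyl at C3 would lie beta to the C1 acyloxy group (E1cB loss) and an ester there could not be told from ring B on reduction.
5. Ring order: A (from the phenol), B (step 4), E (step 20), C (step 23), D (step 24).

Key step: step 4

Conventions:
- C1 is the quaternary O-bearing carbon; C2 and C3 are the pyrrolidine CH2 and N–CH.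
- C5–C8 are the four azepine CH2 groups counted from N; C9=C9a is the enamine, with C9a on N.
- C10 bears ethyl and C11 bears OH.
- C12, C13 and C14 are the CH, CHMe and C=O of ring B; C18–C21 are ring E from O–CH to C=O.
- The top face of ring A is the face of the C2 arm and H-12. The bottom face is the face of ring B.

Assumption: the sense of induction of the chiral organocatalyst of step 18 is taken as drawn; both antipodes are accessible, so the mirror-image catalyst would be used if the sense proved opposite. Both antipodes of the step 4 organocatalyst are also accessible, and the one that gives 6 is used.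

**Step 1**
Reactants: 1 3-(4-hydroxyphenyl)propan-1-ol
Product: 2 4-[3-(tert-butyldimethylsilyloxy)propyl]phenol
Conditions: TBSCl (1.05 equiv), imidazole, CH2Cl2/DMF, 0 °C
Reagents that add atoms: tert-butyldimethylsilyl chloride, CC(C)(C)[Si](C)(C)Cl
Why: Chemoselective O-silylation, in which the unhindered primary alcohol is silylated under imidazole catalysis faster than the neutral, less nucleophilic phenol, so one equivalent of chlorosilane should give the mono-ether.

**Step 2**
Reactants: 2 4-[3-(tert-butyldimethylsilyloxy)propyl]phenol
Product: 3 4-hydroxy-4-[3-(TBS-oxy)propyl]cyclohexa-2,5-dienone (achiral p-quinol)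
Conditions: PhI(OAc)2, MeCN/H2O (4:1), 0 °C
Reagents that add atoms: water, O
Why: Hypervalent-iodine oxidative dearomatisation, in which the oxidised phenol is trapped at its substituted para carbon by water, present in large excess, while the bulky silyl ether oxygen is too poor a nucleophile to compete by spirocyclisation.

**Step 3**
Reactants: 3 p-quinol; 4 acryloyl chloride
Product: 5 4-acryloyloxy-4-[3-(TBS-oxy)propyl]cyclohexa-2,5-dienone (achiral quinol acrylate)
Conditions: Et3N, DMAP (cat.), CH2Cl2, −20 → 0 °C
Reagents that add atoms: acryloyl chloride (4), C=CC(=O)Cl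
Why: DMAP-catalysed O-acylation of the tertiary hydroxyl, the only nucleophilic site, should give the acrylate, which keeps a mirror plane through C1 and C10.

**Step 4**
Reactants: 5 achiral quinol acrylate
Product: 6 cis-fused alpha-methylene lactone enone (rings A and B; C10 ketone; C9=C9a; C2 arm and H-12 on the top face)
Conditions: N-[1-(diphenylphosphanyl)-3-methylbutan-2-yl]-4-methylbenzenesulfonamide (10 mol %, antipode chosen for the (1R,12R) product), toluene, 0 °C → rt
Reagents that add atoms: none
Why: The phosphine adds to the acrylate beta carbon, the phosphonium enolate so formed attacks one dienone beta carbon (C12) through C13, and proton transfer followed by loss of the phosphine regenerates the catalyst and the exocyclic C13 methylene. The closest known reaction type is this one itself, the phosphine-catalysed enantioselective intramolecular Rauhut–Currier (vinylogous Morita–Baylis–Hillman) desymmetrisation of 4,4-disubstituted cyclohexadienone acrylates to alpha-methylene-gamma-butyrolactones. Ring B closes in the 5-exo-trig mode, and the short O–C14–C13 tether can reach C12 only on the face that carries the C1 oxygen, which enforces the cis fusion. C1 becomes stereogenic through the choice between the two enantiotopic alkenes and C12 through the tether, so the catalyst, whose sulfonamide N–H holds the dienone carbonyl while its branched backbone screens one alkene, sets both centres in one event. The step needs enantiotopic-group selectivity, supplied by the catalyst, and site selectivity of the phosphine for the unsubstituted acrylate terminus over the dienone beta carbons, which the substrate secures because those carbons adjoin quaternary C1. The silyl ether arm has no acidic or electrophilic site and stays out of the reaction.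

**Step 5**
Reactants: 6 alpha-methylene lactone enone
Product: 7 C13-methyl lactone enone (methyl on the concave face of ring B and cis to C11)
Conditions: H2 (1 atm), RhCl(PPh3)3 (5 mol %), PhH/EtOH (1:1), rt, stopped after one equivalent of H2
Reagents that add atoms: none
Why: Homogeneous hydrogenation in which RhCl(PPh3)3 selects on steric grounds, so the exposed 1,1-disubstituted C13 methylene is reduced before the C9=C9a alkene that adjoins quaternary C1, and hydrogen is expected on the convex face of ring B (the face of H-12, away from the C11 methylene of ring A), which leaves the new C13 methyl on the concave face as in the target.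

**Step 6**
Reactants: 7 C13-methyl lactone enone
Product: 9 C11 ketol (OH expected on the top face), via TMS dienol ether 8 (not isolated)
Conditions: TMSOTf, Et3N, CH2Cl2, 0 °C; DMDO, acetone/CH2Cl2, −40 °C; citric acid (cat.), MeOH, rt
Reagents that add atoms: dimethyldioxirane, CC1(C)OO1; trimethylsilyl triflate, C[Si](C)(C)OS(=O)(=O)C(F)(F)F (silicon in 8 only)
Why: Rubottom oxidation, in which the enone can enolise only toward C11 because C1 is quaternary, the electron-rich C10=C11 bond of the single 2-silyloxydiene is oxidised in preference to the electron-poor alkene, attack is expected anti to ring B, and the C11 configuration formed here is of no consequence since step 8 passes through the planar enolate.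

**Step 7**
Reactants: 9 C11 ketol
Product: 10 C11 top-face TBS ether
Conditions: TBSOTf, 2,6-lutidine, CH2Cl2, −78 → 0 °C
Reagents that add atoms: tert-butyldimethylsilyl triflate, CC(C)(C)[Si](C)(C)OS(=O)(=O)C(F)(F)F
Why: O-silylation with a silyl triflate and a hindered pyridine base protects the hindered secondary ketol without enolisation and without ever forming an alkoxide.

**Step 8**
Reactants: 10 C11 top-face TBS ether
Product: 12 C11 bottom-face TBS ether, via potassium dienolate 11 (not isolated)
Conditions: KN(SiMe3)2 (1.05 equiv), THF, −78 °C; AcOH in THF, −78 °C, rapid addition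
Reagents that add atoms: potassium hexamethyldisilazide, [K+].C[Si](C)(C)[N-][Si](C)(C)C (potassium in 11 only)
Why: Epimerisation by kinetic protonation of an enolate, in which C11–H is the only ketone alpha hydrogen, the cross-conjugated dienolate is planar at C11, and the proton is returned to the open top face anti to ring B (the same bias that guided the oxidant in step 6), which turns the silyloxy group to the bottom face, cis to C13 as in the target, without a free bottom-face hydroxyl ever being exposed.

**Step 9**
Reactants: 12 C11 bottom-face TBS ether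
Product: 13 C9–C9a epoxy ketone (epoxide expected on the top face)
Conditions: t-BuOOH (decane), BnNMe3OH (10 mol %), THF, −20 → 0 °C
Reagents that add atoms: tert-butyl hydroperoxide, CC(C)(C)OO
Why: Weitz–Scheffer nucleophilic epoxidation, in which the peroxide anion adds to C9a anti to the axial C1–O bond and the enolate closes on oxygen, while the weak catalytic base should not epimerise C11, whose hydrogen is now equatorial and poorly aligned with the carbonyl; the epoxide configuration is erased in step 11.

**Step 10**
Reactants: 13 epoxy ketone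
Product: 15 C9a allylic alcohol (C9=C10), via epoxy hydrazone 14 (not isolated)
Conditions: N2H4·H2O, AcOH (cat.), MeOH, 0 °C → rt
Reagents that add atoms: hydrazine hydrate, NN.O (nitrogen in 14 only)
Why: Wharton transposition, in which the C10 hydrazone opens the epoxide to a vinyl diazene that loses nitrogen, moving the alkene to C9=C10 and leaving the oxygen on C9a with retention, after which C11 is no longer epimerisable.

**Step 11**
Reactants: 15 C9a allylic alcohol
Product: 16 transposed C9a enone
Conditions: Dess–Martin periodinane, CH2Cl2, rt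
Reagents that add atoms: none
Why: Dess–Martin oxidation of the only free hydroxyl under near-neutral conditions should give the enone with carbonyl at C9a and beta carbon at C10.

**Step 12**
Reactants: 16 C9a enone
Product: 17 C9 iodo enone
Conditions: I2, pyridine/CH2Cl2 (1:1), 0 °C → rt
Reagents that add atoms: iodine, II
Why: Alpha-iodination of an enone by the pyridine addition, iodination and elimination sequence (Baylis–Hillman type) places iodine on C9, the only enone alpha carbon, under conditions known to tolerate gamma-silyloxy groups.

**Step 13**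
Reactants: 18 1-chloro-4-iodobutane
Product: 19 4-chlorobutylzinc iodide (THF solution)
Conditions: Zn dust (activated with BrCH2CH2Br and TMSCl), LiCl, THF, 30 °C
Reagents that add atoms: zinc, [Zn]
Why: Direct zinc insertion occurs far faster into the C–I than into the C–Cl bond, so the chloride end is kept.

**Step 14**
Reactants: 17 C9 iodo enone; 19 4-chlorobutylzinc iodide
Product: 20 C9 (4-chlorobutyl) enone
Conditions: Pd(dba)2 (5 mol %), P(2-furyl)3 (10 mol %), THF/DMF, rt
Reagents that add atoms: 4-chlorobutylzinc iodide (19), ClCCCC[Zn]I
Why: Negishi coupling, in which zerovalent palladium inserts into the C9–I bond and the alkylzinc transfers the C5–C8 chain under base-free conditions that leave lactone, ketone, silyl ethers and alkyl chloride untouched.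

**Step 15**
Reactants: 20 C9 (4-chlorobutyl) enone
Product: 22 C10-ethyl C9a ketone (C9 epimers), via TMS enol ether 21 (not isolated)
Conditions: EtMgBr (2 equiv per Cu), CuBr·SMe2, TMSCl, THF, −78 °C; citric acid, MeOH/THF, 0 °C
Reagents that add atoms: ethylmagnesium bromide, CC[Mg]Br; chlorotrimethylsilane, C[Si](C)(C)Cl (silicon in 21 only)
Why: Chlorosilane-accelerated cuprate conjugate addition, in which ethyl enters C10 axially from the top face, anti to the axial C11 silyloxy group and trans to the C12 substituent (both effects matched), giving the trans Et/O relationship, while C9 forms as a mixture that converges when it becomes sp2 in step 24.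

**Step 16**
Reactants: 22 C10-ethyl C9a ketone
Product: 23 C18 primary alcohol
Conditions: HF·pyridine, pyridine, THF, 0 °C
Reagents that add atoms: none
Why: Selective desilylation, since buffered HF cleaves the unhindered primary TBS ether much faster than the secondary one wedged between C10 and C12, and the medium does not ketalise the hydroxy ketone.

**Step 17**
Reactants: 23 C18 primary alcohol
Product: 24 C18 aldehyde
Conditions: Dess–Martin periodinane, CH2Cl2, 0 °C → rt
Reagents that add atoms: none
Why: Dess–Martin oxidation gives an aldehyde whose alpha carbon C3 is separated from the C1 acyloxy group by C2, so no beta-elimination pathway exists.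

**Step 18**
Reactants: 24 C18 aldehyde
Product: 25 (3R)-3-chloro C18 aldehyde (used crude)
Conditions: NCS, (2S,5S)-2,5-diphenylpyrrolidine (10 mol %), CH2Cl2, 0 °C → rt
Reagents that add atoms: N-chlorosuccinimide, O=C1CCC(=O)N1Cl
Why: Enamine-catalysed asymmetric alpha-chlorination, in which only the aldehyde (not the hindered ketone) forms an enamine and the C2-symmetric amine screens one enamine face, so C3 is set by the catalyst independently of the remote core.

**Step 19**
Reactants: 26 ethyl 2-(bromomethyl)acrylate
Product: 27 [2-(ethoxycarbonyl)allyl]zinc bromide (THF solution)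
Conditions: Zn dust, LiCl, THF, 0 °C
Reagents that add atoms: zinc, [Zn]
Why: Zinc inserts readily into the allylic C–Br bond, and preforming the reagent keeps zinc metal away from the alpha-chloro aldehyde and the alpha-acyloxy ketone.

**Step 20**
Reactants: 25 (3R)-3-chloro C18 aldehyde; 27 [2-(ethoxycarbonyl)allyl]zinc bromide
Product: 29 alpha-methylene ring E lactone (3R chloride; 18S), via anti chlorohydrin ester 28 (not isolated)
Conditions: THF, −78 → −20 °C; then PPTS (cat.), CH2Cl2, rt
Reagents that add atoms: [2-(ethoxycarbonyl)allyl]zinc bromide (27), CCOC(=O)C(=C)C[Zn]Br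
Why: Carbonyl 2-(alkoxycarbonyl)allylation followed by lactonisation, in which the aldehyde reacts at low temperature in preference to the hindered ketone and C18 is set by the polar Felkin–Anh (Cornforth) preference of alpha-chloro aldehydes for the 1,2-anti chlorohydrin, the relationship needed for inversion at C3 later.

**Step 21**
Reactants: 29 alpha-methylene ring E lactone
Product: 30 ring E lactone with C20 methyl (C5 and C3 dichloride)
Conditions: H2 (1 atm), Rh/Al2O3 (5 wt %), EtOAc, rt
Reagents that add atoms: none
Why: Heterogeneous hydrogenation delivers hydrogen to the face of ring E opposite the C18 substituent (also if the alkene first migrates into the ring), giving the cis C18/C20 lactone, while ketone and alkyl chlorides are inert.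

**Step 22**
Reactants: 30 dichloride
Product: 31 C5 azide
Conditions: NaN3, DMSO, 60 °C
Reagents that add atoms: sodium azide, [Na+].[N-]=[N+]=[N-]
Why: SN2 displacement in which the primary C5 chloride reacts far faster than the secondary C3 chloride, which is branched and deactivated by the adjacent C18–O bond; no iodide is added because halide exchange at C3 would erode its configuration.

**Step 23**
Reactants: 31 C5 azide
Product: 33 ring C cyclic imine (N=C9a), via iminophosphorane 32 (not isolated)
Conditions: PMe3, toluene, rt; then 4 Å MS, 90 °C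
Reagents that add atoms: trimethylphosphine, CP(C)C (phosphorus in 32 only)
Why: Staudinger reaction followed by intramolecular aza-Wittig reaction, a known route to seven-membered cyclic imines from omega-azido ketones, here helped by the electron-withdrawing C1 acyloxy group on the carbonyl and by the small, electron-rich phosphine.

**Step 24**
Reactants: 33 ring C cyclic imine
Product: 35 C11 TBS ether of the target, via iminium chloride 34 (not isolated)
Conditions: i-Pr2NEt, MeCN, 90 °C (sealed tube)
Reagents that add atoms: none
Why: Intramolecular N-alkylation of a cyclic imine, in which the nitrogen lone pair points to the C1 side and displaces the C3 chloride 5-exo-tet with inversion (3R chloride to 3S amine, syn to the C18 oxygen), after which the base removes the only alpha hydrogen of the iminium ion, at C9, to give the tetrasubstituted enamine, attack through C9 being disfavoured because it would build a strained bridged quaternary centre.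

**Step 25**
Reactants: 35 C11 TBS ether of the target
Product: 36 CNP0154902.1 (target)
Conditions: HF·pyridine, pyridine, THF, 0 °C → rt
Reagents that add atoms: none
Why: Fluoride-mediated desilylation in a weakly acidic, non-basic medium frees the C11 hydroxyl without forming its alkoxide, so the acyl group of ring B should not migrate from the C1 oxygen to the cis C11 oxygen, and reversible protonation of the enamine is undone on mild basic work-up.

**Compound list**
1 | 3-(4-hydroxyphenyl)propan-1-ol | OCCCc1ccc(O)cc1 | starting material
2 | 4-[3-(tert-butyldimethylsilyloxy)propyl]phenol | CC(C)(C)[Si](C)(C)OCCCc1ccc(O)cc1 | intermediate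
3 | 4-hydroxy-4-[3-(TBS-oxy)propyl]cyclohexa-2,5-dienone (achiral p-quinol) | CC(C)(C)[Si](C)(C)OCCCC1(O)C=CC(=O)C=C1 | intermediate
4 | acryloyl chloride | C=CC(=O)Cl | starting material
5 | 4-acryloyloxy-4-[3-(TBS-oxy)propyl]cyclohexa-2,5-dienone (achiral quinol acrylate) | C=CC(=O)OC1(CCCO[Si](C)(C)C(C)(C)C)C=CC(=O)C=C1 | intermediate
6 | cis-fused alpha-methylene lactone enone | O=C1C=C[C@@]2(CCCO[Si](C)(C)C(C)(C)C)OC(=O)C(=C)[C@H]2C1 | intermediate
7 | C13-methyl lactone enone | O=C1C=C[C@@]2(CCCO[Si](C)(C)C(C)(C)C)OC(=O)[C@@H](C)[C@H]2C1 | intermediate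
8 | C10 TMS dienol ether | C[Si](C)(C)OC=1C=C[C@@]2(CCCO[Si](C)(C)C(C)(C)C)OC(=O)[C@@H](C)[C@H]2C=1 | intermediate (not isolated)
9 | C11 ketol, OH on the top face | O=C1C=C[C@@]2(CCCO[Si](C)(C)C(C)(C)C)OC(=O)[C@@H](C)[C@H]2[C@@H]1O | intermediate
10 | C11 top-face TBS ether | O=C1C=C[C@@]2(CCCO[Si](C)(C)C(C)(C)C)OC(=O)[C@@H](C)[C@H]2[C@@H]1O[Si](C)(C)C(C)(C)C | intermediate
11 | potassium C10 dienolate | [K+].[O-]C=1C=C[C@@]2(CCCO[Si](C)(C)C(C)(C)C)OC(=O)[C@@H](C)[C@H]2C=1O[Si](C)(C)C(C)(C)C | intermediate (not isolated)
12 | C11 bottom-face TBS ether | O=C1C=C[C@@]2(CCCO[Si](C)(C)C(C)(C)C)OC(=O)[C@@H](C)[C@H]2[C@H]1O[Si](C)(C)C(C)(C)C | intermediate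
13 | C9–C9a epoxy ketone | O=C1[C@@H]3O[C@@H]3[C@@]2(CCCO[Si](C)(C)C(C)(C)C)OC(=O)[C@@H](C)[C@H]2[C@H]1O[Si](C)(C)C(C)(C)C | intermediate
14 | epoxy hydrazone | NN=C1[C@@H]3O[C@@H]3[C@@]2(CCCO[Si](C)(C)C(C)(C)C)OC(=O)[C@@H](C)[C@H]2[C@H]1O[Si](C)(C)C(C)(C)C | intermediate (not isolated)
15 | C9a allylic alcohol | C1=C[C@H](O)[C@@]2(CCCO[Si](C)(C)C(C)(C)C)OC(=O)[C@@H](C)[C@H]2[C@H]1O[Si](C)(C)C(C)(C)C | intermediate
16 | transposed C9a enone | C1=CC(=O)[C@@]2(CCCO[Si](C)(C)C(C)(C)C)OC(=O)[C@@H](C)[C@H]2[C@H]1O[Si](C)(C)C(C)(C)C | intermediate
17 | C9 iodo enone | C1=C(I)C(=O)[C@@]2(CCCO[Si](C)(C)C(C)(C)C)OC(=O)[C@@H](C)[C@H]2[C@H]1O[Si](C)(C)C(C)(C)C | intermediate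
18 | 1-chloro-4-iodobutane | ClCCCCI | starting material
19 | 4-chlorobutylzinc iodide | ClCCCC[Zn]I | intermediate (used as solution)
20 | C9 (4-chlorobutyl) enone | C1=C(CCCCCl)C(=O)[C@@]2(CCCO[Si](C)(C)C(C)(C)C)OC(=O)[C@@H](C)[C@H]2[C@H]1O[Si](C)(C)C(C)(C)C | intermediate
21 | C9a TMS enol ether | CC[C@@H]1C(CCCCCl)=C(O[Si](C)(C)C)[C@@]2(CCCO[Si](C)(C)C(C)(C)C)OC(=O)[C@@H](C)[C@H]2[C@H]1O[Si](C)(C)C(C)(C)C | intermediate (not isolated)
22 | C10-ethyl C9a ketone (C9 epimers) | CC[C@@H]1C(CCCCCl)C(=O)[C@@]2(CCCO[Si](C)(C)C(C)(C)C)OC(=O)[C@@H](C)[C@H]2[C@H]1O[Si](C)(C)C(C)(C)C | intermediate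
23 | C18 primary alcohol | CC[C@@H]1C(CCCCCl)C(=O)[C@@]2(CCCO)OC(=O)[C@@H](C)[C@H]2[C@H]1O[Si](C)(C)C(C)(C)C | intermediate
24 | C18 aldehyde | CC[C@@H]1C(CCCCCl)C(=O)[C@@]2(CCC=O)OC(=O)[C@@H](C)[C@H]2[C@H]1O[Si](C)(C)C(C)(C)C | intermediate
25 | (3R)-3-chloro C18 aldehyde | CC[C@@H]1C(CCCCCl)C(=O)[C@@]2(C[C@@H](Cl)C=O)OC(=O)[C@@H](C)[C@H]2[C@H]1O[Si](C)(C)C(C)(C)C | intermediate
26 | ethyl 2-(bromomethyl)acrylate | C=C(CBr)C(=O)OCC | starting material
27 | [2-(ethoxycarbonyl)allyl]zinc bromide | CCOC(=O)C(=C)C[Zn]Br | intermediate (used as solution)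
28 | anti chlorohydrin ester | CC[C@@H]1C(CCCCCl)C(=O)[C@@]2(C[C@@H](Cl)[C@@H](O)CC(=C)C(=O)OCC)OC(=O)[C@@H](C)[C@H]2[C@H]1O[Si](C)(C)C(C)(C)C | intermediate (not isolated)
29 | alpha-methylene ring E lactone | CC[C@@H]1C(CCCCCl)C(=O)[C@@]2(C[C@@H](Cl)[C@@H]3CC(=C)C(=O)O3)OC(=O)[C@@H](C)[C@H]2[C@H]1O[Si](C)(C)C(C)(C)C | intermediate
30 | ring E lactone with C20 methyl (dichloride) | CC[C@@H]1C(CCCCCl)C(=O)[C@@]2(C[C@@H](Cl)[C@@H]3C[C@H](C)C(=O)O3)OC(=O)[C@@H](C)[C@H]2[C@H]1O[Si](C)(C)C(C)(C)C | intermediate
31 | C5 azide | CC[C@@H]1C(CCCCN=[N+]=[N-])C(=O)[C@@]2(C[C@@H](Cl)[C@@H]3C[C@H](C)C(=O)O3)OC(=O)[C@@H](C)[C@H]2[C@H]1O[Si](C)(C)C(C)(C)C | intermediate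
32 | C5 iminophosphorane | CC[C@@H]1C(CCCCN=P(C)(C)C)C(=O)[C@@]2(C[C@@H](Cl)[C@@H]3C[C@H](C)C(=O)O3)OC(=O)[C@@H](C)[C@H]2[C@H]1O[Si](C)(C)C(C)(C)C | intermediate (not isolated)
33 | ring C cyclic imine | CC[C@@H]1C2CCCCN=C2[C@@]3(C[C@@H](Cl)[C@@H]4C[C@H](C)C(=O)O4)OC(=O)[C@@H](C)[C@H]3[C@H]1O[Si](C)(C)C(C)(C)C | intermediate
34 | ring D iminium chloride | CC[C@@H]1C2C3=[N+](CCCC2)[C@H]([C@@H]2C[C@H](C)C(=O)O2)C[C@@]32OC(=O)[C@@H](C)[C@H]2[C@H]1O[Si](C)(C)C(C)(C)C.[Cl-] | intermediate (not isolated)
35 | C11 TBS ether of the target | CC[C@@H]1C2=C3N(CCCC2)[C@H]([C@@H]2C[C@H](C)C(=O)O2)C[C@@]32OC(=O)[C@@H](C)[C@H]2[C@H]1O[Si](C)(C)C(C)(C)C | intermediate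
36 | CNP0154902.1 | CC[C@@H]1C2=C3N(CCCC2)[C@H]([C@@H]2C[C@H](C)C(=O)O2)C[C@@]32OC(=O)[C@@H](C)[C@H]2[C@H]1O | target

**Step count**
Total: 25 steps. Longest linear sequence: 23 steps (steps 1–12, 14–18 and 20–25, from 1).

**Steps most likely to fail**

Step 8. Return of the proton to the dienolate may show poor facial selectivity. The silyl group may also wander between the two enediolate oxygens before the quench. The fallback replaces enolate chemistry by an SN2 inversion and sets out from 9.
- A Mitsunobu reaction with chloroacetic acid (PPh3, DIAD, toluene, 0 °C) should invert C11 to give the bottom-face chloroacetate F1.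
- Thiourea in EtOH removes the chloroacetyl group under near-neutral conditions to give the bottom-face ketol F2.
- F2 is silylated at once with TBSOTf and 2,6-lutidine so that its hydroxyl has no chance to attack the ring B carbonyl.
- The route is rejoined at 12.

Step 5. Hydrogen may be delivered to both faces of the C13 methylene, because the C2 arm sits on the convex face of ring B. The fallback changes the order of events so that a substituent blocks the unwanted face, and sets out from 6.
- Soft enolisation (TMSOTf, Et3N) gives the methylene-lactone TMS dienol ether F3.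
- DMDO and then acidic methanol give the methylene-lactone C11 ketol F4.
- TBSOTf and 2,6-lutidine give the methylene-lactone C11 top-face TBS ether F5.
- In F5 the equatorial silyloxy group on C11 lies beside the concave face of the methylene, so hydrogenation with RhCl(PPh3)3 should be forced onto the convex face.
- The route is rejoined at 10.

Step 23. The iminophosphorane may fail to engage the C9a carbonyl, which is flanked by quaternary C1 and tertiary C9, so that ring C does not close. The fallback replaces the aza-Wittig reaction by a Lewis-acid-driven dehydrative condensation and sets out from 31.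
- Staudinger reduction (PMe3, THF/H2O) gives the C5 primary amine F6.
- F6 is condensed with the ketone by TiCl4 and Et3N in CH2Cl2 at 0 °C.
- The route is rejoined at 33.

**Further compounds**
F1 | step 8 | bottom-face C11 chloroacetate | O=C1C=C[C@@]2(CCCO[Si](C)(C)C(C)(C)C)OC(=O)[C@@H](C)[C@H]2[C@H]1OC(=O)CCl
F2 | step 8 | bottom-face C11 ketol | O=C1C=C[C@@]2(CCCO[Si](C)(C)C(C)(C)C)OC(=O)[C@@H](C)[C@H]2[C@H]1O
F3 | step 5 | methylene-lactone TMS dienol ether | C[Si](C)(C)OC=1C=C[C@@]2(CCCO[Si](C)(C)C(C)(C)C)OC(=O)C(=C)[C@H]2C=1
F4 | step 5 | methylene-lactone C11 ketol | O=C1C=C[C@@]2(CCCO[Si](C)(C)C(C)(C)C)OC(=O)C(=C)[C@H]2[C@@H]1O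
F5 | step 5 | methylene-lactone C11 top-face TBS ether | O=C1C=C[C@@]2(CCCO[Si](C)(C)C(C)(C)C)OC(=O)C(=C)[C@H]2[C@@H]1O[Si](C)(C)C(C)(C)C
F6 | step 23 | C5 primary amine | CC[C@@H]1C(CCCCN)C(=O)[C@@]2(C[C@@H](Cl)[C@@H]3C[C@H](C)C(=O)O3)OC(=O)[C@@H](C)[C@H]2[C@H]1O[Si](C)(C)C(C)(C)C
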